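Remark on the chemistry: the target is flat and achiral, with no stereocentre and no stable axis. The demand for a single enantiomer is therefore met trivially, and no SMILES below needs a stereodescriptor. Compounds 10 and 12 each hold one enolisable, racemic centre that vanishes in step 6.

## Structural features

The target is a flavone. Benzo ring A (C4a, C5, C6, C7, C8, C8a) is fused along C4a–C8a to the 4-pyranone ring C (O1, C2, C3, C4), and aryl ring B is joined by the C2–C1′ bond. Ring A is hexasubstituted: five contiguous oxygens alternate strictly (O1 on C8a, OMe on C8, OH on C7, OMe on C6, OH on C5), next to the acyl carbon C4 on C4a. C3 bears an enol-ether OMe, and ring B is a 1,2,4-trimethoxybenzene attached through its C5, so only C3′–H and C6′–H remain on the skeleton. There is no stereocentre, so nothing has to be controlled in three dimensions. Three points are fragile: the penta-oxygenated ring A with two free phenols (easily oxidised to quinones), the methyl ethers near the carbonyl system (3-OMe, 6-OMe, 2′-OMe, cleaved by chelating Lewis acids), and ring C, which opens in hot base (Wessely–Moser equilibration). The real difficulty is ring A. Two of its five oxygens must stay free while their direct neighbours are methylated, and the C4–C4a bond must be made at the last and most crowded carbon. The key step exploits a latent mirror plane through C4a and C7: once C4–C4a and O1–C2 are cut, O1 and 5-OH become equivalent, 8-OMe and 6-OMe become equivalent, and C4a is the only C–H of a free triol, flanked by the two equivalent OH groups. A 1,3-bis-electrophile holding C4, C3(OMe), C2 and ring B can therefore be laid on this C–H/O–H pair in only one way, and 5-OH and 7-OH are simply the hydroxyls left over.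

## Logic of the disconnections

**13 ⇒ 6 + 10 (through 12 and 11).**
- Bonds cut: C4–C4a and O1–C2, so ring C is lifted off ring A in one stroke.
- Route in one sentence: a thermal, acid-free [3+3] annulation of unprotected, mirror-symmetric 6 with the acylketene 11 released from 10. This sentence does not fit the acyl-transfer or chalcone routes, where ring A enters as an acetophenone and the key step forms C2–C3.
- Reason: the cut uncovers the mirror plane of ring A, removes every regiochemical choice, and makes protecting groups unnecessary in the last step.
- Gain: a C21 hexasubstituted bicycle falls into a C8 and a C14 monocyclic arene, joined convergently in the final operation.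
- Demand: 10 must react in the chromone sense (C4 to carbon, C2 to oxygen), C-acylation must win over O-acylation, and 6 must survive heat, which requires strict exclusion of oxygen.

**10 ⇒ 7 + 8 (through 9).**
- Bond cut: the bond between the aroyl carbon (future C2) and the methoxy-bearing carbon (future C3).
- Reason: the 3-OMe group is bought with 8, and the whole of ring B with 7, so no oxidation or methylation at C3 is needed later.
- Gain: two catalogue compounds.
- Demand: C-acylation of an ester enolate without self-condensation, with enough base to hold the more acidic product as its enolate.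

**6 ⇒ 5.**
- Bond cut: the O–CH2Ph bond on the oxygen that becomes 7-OH.
- Reason: 6 is the most oxidisable compound of the route and should be released only under neutral, reductive conditions just before use.
- Gain: all earlier chemistry runs on a stable ether.
- Demand: an air-free hand-over to step 6.

**5 ⇒ 3 (through 4).**
- Bonds cut: the two aryl C–O bonds of the oxygens that become O1 and 5-OH.
- Reason: both are installed at once, and symmetrically, from two C–Br bonds.
- Gain: the penta-oxygenated ring is reduced to a tri-oxygenated one.
- Demand: a twofold ipso-hydroxylation that does not need oxidative addition into a phenolate, hence the passage through boron in 4.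

**3 ⇒ 2.**
- Bonds cut: two C–Br bonds.
- Reason: the two OMe groups of 2 direct to exactly the two carbons that need oxygen, and leave free the carbon that becomes C4a.
- Gain: a symmetric dihalide in one operation.
- Demand: the central oxygen must not direct, so it must be masked and twisted out of conjugation.

**2 ⇒ 1.**
- Bond cut: O–CH2Ph.
- Reason: the free OH of 1 would direct an electrophile para, onto the future C4a.
- Gain: 1 is a bulk chemical that already holds 6-OMe, 7-O and 8-OMe in the right pattern.
- Demand: simple O-alkylation of a hindered phenol.

## Other disconnections considered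

**Alternative 1:** cut C2–C3 and O1–C2 (Allan–Robinson or Baker–Venkataraman logic), the first plan that comes to mind.
- Precursor: ring A would carry C4 and C3 as 1-(2,4,6-trihydroxy-3,5-dimethoxyphenyl)-2-methoxyethan-1-one A1, reached from 6 by a Houben–Hoesch methoxyacetylation.
- Forward key step: aroylation with 9, O→C acyl transfer and cyclodehydration. This would give the 7-O-aroyl flavone, 5-hydroxy-3,6,8-trimethoxy-4-oxo-2-(2,4,5-trimethoxyphenyl)-4H-chromen-7-yl 2,4,5-trimethoxybenzoate A2, and 13 after saponification.
- Ground for preferring the chosen plan: the key step of this alternative forms only the bonds to C2. The hard C4–C4a bond is left to a separate acid-mediated acylation of the same fragile triol.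
- Further ground: the three phenols of A1 each consume the aroyl donor, or call for protecting groups that forfeit the symmetry. Three to four operations from 6 would replace the single step 6.

**Alternative 2:** cut C2–C1′.
- Forward key step: a dehydrogenative coupling (Pd(II)/Ag(I) oxidative Heck type, or anodic) of C2–H of 5,7-dihydroxy-3,6,8-trimethoxy-4H-chromen-4-one A3 with C5–H of 1,2,4-trimethoxybenzene A4. It uses the most nucleophilic carbon of ring B.
- Ground, structure: A3 still contains the whole ring A problem and would itself come from A1 plus a C1 unit, so more steps precede the key step than in Alternative 1.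
- Ground, mechanism: aryl–Pd addition across C2=C3 places Pd on C3, which bears OMe and has no syn β-hydrogen, so turnover depends on enolate epimerisation.
- Ground, chemoselectivity: the oxidant or anode potential needed to engage A4 lies above that at which the 5,7-dihydroxy-6,8-dimethoxy ring is oxidised and A4 homocouples. Protection and deprotection would be added.

**Alternative 3:** cut O1–C2 and C3–OMe.
- Forward key step: I⁺-induced 6-endo-dig cyclisation of 1-[4-(benzyloxy)-2,3,5,6-tetramethoxyphenyl]-3-(2,4,5-trimethoxyphenyl)prop-2-yn-1-one A5, in which an ortho OMe attacks and loses its methyl. The product would be 7-(benzyloxy)-3-iodo-5,6,8-trimethoxy-2-(2,4,5-trimethoxyphenyl)-4H-chromen-4-one A6.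
- Completion: copper-mediated methoxylation to 7-(benzyloxy)-3,5,6,8-tetramethoxy-2-(2,4,5-trimethoxyphenyl)-4H-chromen-4-one A7, then chelation-controlled cleavage of 5-OMe and removal of benzyl.
- Ground: the symmetry of ring A is used here too, but every oxygen must first be masked, and two must later be unmasked by two different logics.
- Further ground: the iodonium source also attacks ring B, C3–O needs a step of its own, and at least four steps follow completion of ring A instead of one.

Key step: step 6

## Route

Step 1
Reactants: 1 2,6-dimethoxyphenol (syringol)
Product: 2 2-(benzyloxy)-1,3-dimethoxybenzene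
Conditions: BnBr (1.1 equiv), K2CO3, DMF, 60 °C
Reagents that add atoms: benzyl bromide, BrCc1ccccc1
Why: Williamson ether synthesis; both ortho positions are blocked, so only O-alkylation is open. The benzyl group switches off the para-directing power of the free OH, which would otherwise send electrophiles to the one carbon that must stay C–H.

Step 2
Reactants: 2 2-(benzyloxy)-1,3-dimethoxybenzene
Product: 3 3-(benzyloxy)-1,5-dibromo-2,4-dimethoxybenzene
Conditions: NBS (2.1 equiv), MeCN, 0 °C to rt, dark
Reagents that add atoms: N-bromosuccinimide, O=C1CCC(=O)N1Br
Why: Twofold electrophilic aromatic bromination; C4 and C6 of 2 are each para to one OMe and ortho to the other, whereas C5 is para only to the OBn group, which its two neighbours twist out of conjugation. The first bromine further deactivates its own ortho position C5, so the second should enter at C6. The unactivated phenyl ring and the benzylic CH2 should be spared under ionic conditions in the dark.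

Step 3
Reactants: 3 3-(benzyloxy)-1,5-dibromo-2,4-dimethoxybenzene
Product: 5 5-(benzyloxy)-4,6-dimethoxybenzene-1,3-diol, via bis(pinacol boronate) 4 (not isolated)
Conditions: B2pin2 (2.5 equiv), PdCl2(dppf) (5 mol %), KOAc, 1,4-dioxane, 90 °C; then THF, aq NaOH, 30% H2O2, 0 °C
Reagents that add atoms: bis(pinacolato)diboron, CC1(C)OB(OC1(C)C)B1OC(C)(C)C(C)(C)O1 (boron and pinacol of 4); hydrogen peroxide, OO (the two new oxygens of 5)
Why: Twofold Miyaura borylation followed by oxidative 1,2-migration from boron to oxygen (ipso-hydroxylation), which keeps the positions fixed in step 2. Each C–Br has only one ortho substituent, and passing through boron avoids the oxidative addition into an electron-rich bromophenolate that direct hydroxylation would require for the second bromide.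

Step 4
Reactants: 5 5-(benzyloxy)-4,6-dimethoxybenzene-1,3-diol
Product: 6 2,4-dimethoxybenzene-1,3,5-triol
Conditions: H2 (1 atm), 10% Pd/C, degassed EtOAc–MeOH, rt; filtration and concentration under Ar, used at once
Reagents that add atoms: none
Why: Hydrogenolysis of a benzyl aryl ether; nothing else in 5 is reducible. The air-sensitive triol is released without acid, base or oxidant directly before the key step.

Step 5
Reactants: 7 2,4,5-trimethoxybenzoic acid; 8 methyl methoxyacetate
Product: 10 methyl 2-methoxy-3-oxo-3-(2,4,5-trimethoxyphenyl)propanoate (racemic), via acid chloride 9 (not isolated)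
Conditions: 7, (COCl)2, cat. DMF, CH2Cl2, 0 °C to rt, concentrate; 8 and LiHMDS (2.2 equiv each), THF, −78 °C, then 9 in THF, −78 °C; aq NH4Cl
Reagents that add atoms: oxalyl chloride, O=C(Cl)C(=O)Cl (the Cl of 9; none of its atoms remains in 10)
Why: Acid chloride formation, then crossed Claisen-type C-acylation of a lithium ester enolate. The second equivalent of enolate deprotonates the more acidic product and shields it from a second acylation. The new centre is racemic and enolisable, and is erased in step 6.

Step 6
Reactants: 6 2,4-dimethoxybenzene-1,3,5-triol; 10 methyl 2-methoxy-3-oxo-3-(2,4,5-trimethoxyphenyl)propanoate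
Product: 13 5,7-dihydroxy-3,6,8,2',4',5'-hexamethoxyflavone, via acylketene 11 (not isolated), via 1,3-diketone 12 (not isolated)
Conditions: 6 (1.0 equiv), 10 (1.3 equiv), degassed Ph2O (minimum) or neat melt, Ar sweep, 220–240 °C (bath or µW), 15–45 min
Reagents that add atoms: none
Why: Mentzer pyrone synthesis, the thermal and acid-free relative of the Simonis chromone cyclisation, known for phloroglucinol-type phenols and aroylacetates. The enol of 10 loses MeOH through a six-membered transition state to give acylketene 11, the pathway by which α-monosubstituted β-keto esters exchange their alkoxy group on heating. Capture of 11 by an oxygen of 6 gives an aryl ester that reverts to 11 at this temperature, whereas capture by the only C–H carbon (ortho to two OH groups, para to the third, so reacting like a phloroglucinol enol carbon) gives after tautomerisation the doubly chelated diketone 12 and should not revert. Ring C then closes by 6-exo-trig addition of an ortho OH of 12 to the aroyl C=O (future C2) and loss of water to the aromatic 4-pyranone, the argon sweep removing MeOH and water so that the sequence runs one way. Site selectivity is secured by the substrate: 6 has one C–H and its two ortho OH groups are mirror images, so both closures, and any Wessely–Moser opening and reclosure, give the same 13 and leave exactly 5-OH and 7-OH free. The chromone sense is secured because no acid is present, the ketone of 10 is strongly deactivated by the 2′- and 4′-OMe donors and hindered by the α-substituent, and the ketene carbon is by far the stronger electrophile, so carbon bonds to C4 and oxygen to C2 rather than the Pechmann way round. A second C-acylation is impossible because no C–H remains on ring A. No stereocentre is formed, and the labile centre of 10 and 12 disappears.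

## Compound list

1 | 2,6-dimethoxyphenol (syringol) | COc1cccc(OC)c1O | starting material
2 | 2-(benzyloxy)-1,3-dimethoxybenzene | COc1cccc(OC)c1OCc1ccccc1 | intermediate
3 | 3-(benzyloxy)-1,5-dibromo-2,4-dimethoxybenzene | COc1c(Br)cc(Br)c(OC)c1OCc1ccccc1 | intermediate
4 | 2,2'-[5-(benzyloxy)-4,6-dimethoxy-1,3-phenylene]bis(4,4,5,5-tetramethyl-1,3,2-dioxaborolane) | COc1c(B2OC(C)(C)C(C)(C)O2)cc(B2OC(C)(C)C(C)(C)O2)c(OC)c1OCc1ccccc1 | intermediate
5 | 5-(benzyloxy)-4,6-dimethoxybenzene-1,3-diol | COc1c(O)cc(O)c(OC)c1OCc1ccccc1 | intermediate
6 | 2,4-dimethoxybenzene-1,3,5-triol | COc1c(O)cc(O)c(OC)c1O | intermediate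
7 | 2,4,5-trimethoxybenzoic acid | COc1cc(OC)c(C(=O)O)cc1OC | starting material
8 | methyl methoxyacetate | COCC(=O)OC | starting material
9 | 2,4,5-trimethoxybenzoyl chloride | COc1cc(OC)c(C(=O)Cl)cc1OC | intermediate
10 | methyl 2-methoxy-3-oxo-3-(2,4,5-trimethoxyphenyl)propanoate (racemic, enolisable) | COC(=O)C(OC)C(=O)c1cc(OC)c(OC)cc1OC | intermediate
11 | 2-methoxy-3-oxo-3-(2,4,5-trimethoxyphenyl)prop-1-en-1-one (acylketene) | COC(=C=O)C(=O)c1cc(OC)c(OC)cc1OC | intermediate
12 | 2-methoxy-1-(2,4,6-trihydroxy-3,5-dimethoxyphenyl)-3-(2,4,5-trimethoxyphenyl)propane-1,3-dione (racemic, enolisable) | COC(C(=O)c1c(O)c(OC)c(O)c(OC)c1O)C(=O)c1cc(OC)c(OC)cc1OC | intermediate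
13 | 5,7-dihydroxy-3,6,8,2',4',5'-hexamethoxyflavone (achiral) | COc1cc(OC)c(-c2oc3c(OC)c(O)c(OC)c(O)c3c(=O)c2OC)cc1OC | target

## Step count and risk

Total step count: 6.
Longest linear sequence: 5 steps (steps 1, 2, 3, 4 and 6, from 1). Step 5 is the convergent branch.

**Step 6 (key step).**
- What may go wrong: thermal or oxidative breakdown of the penta-oxygenated triol before C-acylation, stalling at the reversible O-acylation stage, and loss of the ketene by hydrolysis and decarboxylation with the water of condensation.
- Fallback (sets out from 10, comes back at 13): the ring A oxygens are installed after ring closure instead of before it. Compound 10 is annulated under the same thermal conditions with commercial phloroglucinol (Oc1cc(O)cc(O)c1), the robust standard nucleophile of this reaction, to give 5,7-dihydroxy-3-methoxy-2-(2,4,5-trimethoxyphenyl)-4H-chromen-4-one F1. Its positions C6 and C8, each activated by two free OH groups, are brominated (NBS, 2 equiv, THF, 0 °C) to 6,8-dibromo-5,7-dihydroxy-3-methoxy-2-(2,4,5-trimethoxyphenyl)-4H-chromen-4-one F2. A twofold copper-mediated Ullmann-type methoxylation (NaOMe, CuBr, DMF–MeOH, 110–120 °C) then replaces both bromines to give 13.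
- Why it is only the reserve: its annulation leaves the ring A problem untouched, ring B competes for the brominating agent, and hydrodebromination can accompany the copper step.

**Step 3.**
- What may go wrong: an incomplete second borylation, protodeborylation of the ortho-alkoxy arylboronate, and over-oxidation of the electron-rich resorcinol by basic peroxide.
- Fallback (sets out from 3, comes back at 6): direct C–O coupling in place of C–B oxidation. Compound 3 is coupled twice with benzyl alcohol (CuI, 3,4,7,8-tetramethyl-1,10-phenanthroline, Cs2CO3, toluene, 110 °C, Ullmann-type ether synthesis) to give the stable 1,3,5-tris(benzyloxy)-2,4-dimethoxybenzene F3. A single neutral hydrogenolysis (H2, Pd/C) unveils all three phenols and gives 6, so no free phenol ever meets an oxidant.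

**Step 4.**
- What may go wrong: air oxidation of the liberated triol during filtration and concentration, so that degraded material enters the key step.
- Fallback (sets out from 5, comes back at 13): the triol is never made. Compound 5 is equally mirror-symmetric and has the same C–H flanked by two OH groups. It is annulated with 10 as in step 6 to give 7-(benzyloxy)-5-hydroxy-3,6,8-trimethoxy-2-(2,4,5-trimethoxyphenyl)-4H-chromen-4-one F4, and hydrogenolysis (H2, Pd/C, EtOAc) as the last operation gives 13.

**Step 5.**
- What may go wrong: self-condensation of the methoxyacetate enolate, quenching of the enolate by proton transfer from the product, and partial O-acylation.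
- Fallback (sets out from 9, comes back at 10): the C3–O bond is made by carbenoid insertion instead of being carried in. Compound 9 is treated with potassium methyl malonate, MgCl2 and Et3N in MeCN (decarboxylative acylation) to give methyl 3-oxo-3-(2,4,5-trimethoxyphenyl)propanoate F5. Diazo transfer (4-acetamidobenzenesulfonyl azide, Et3N, MeCN) gives methyl 2-diazo-3-oxo-3-(2,4,5-trimethoxyphenyl)propanoate F6, and Rh2(OAc)4-catalysed O–H insertion into MeOH gives 10.

## Further compounds

F1 | step 6 | 5,7-dihydroxy-3-methoxy-2-(2,4,5-trimethoxyphenyl)-4H-chromen-4-one | COc1cc(OC)c(-c2oc3cc(O)cc(O)c3c(=O)c2OC)cc1OC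
F2 | step 6 | 6,8-dibromo-5,7-dihydroxy-3-methoxy-2-(2,4,5-trimethoxyphenyl)-4H-chromen-4-one | COc1cc(OC)c(-c2oc3c(Br)c(O)c(Br)c(O)c3c(=O)c2OC)cc1OC
F3 | step 3 | 1,3,5-tris(benzyloxy)-2,4-dimethoxybenzene | COc1c(OCc2ccccc2)cc(OCc2ccccc2)c(OC)c1OCc1ccccc1
F4 | step 4 | 7-(benzyloxy)-5-hydroxy-3,6,8-trimethoxy-2-(2,4,5-trimethoxyphenyl)-4H-chromen-4-one | COc1cc(OC)c(-c2oc3c(OC)c(OCc4ccccc4)c(OC)c(O)c3c(=O)c2OC)cc1OC
F5 | step 5 | methyl 3-oxo-3-(2,4,5-trimethoxyphenyl)propanoate | COC(=O)CC(=O)c1cc(OC)c(OC)cc1OC
F6 | step 5 | methyl 2-diazo-3-oxo-3-(2,4,5-trimethoxyphenyl)propanoate | COC(=O)C(=[N+]=[N-])C(=O)c1cc(OC)c(OC)cc1OC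
A1 | alternative 1 | 1-(2,4,6-trihydroxy-3,5-dimethoxyphenyl)-2-methoxyethan-1-one | COCC(=O)c1c(O)c(OC)c(O)c(OC)c1O
A2 | alternative 1 | 5-hydroxy-3,6,8-trimethoxy-4-oxo-2-(2,4,5-trimethoxyphenyl)-4H-chromen-7-yl 2,4,5-trimethoxybenzoate | COc1cc(OC)c(-c2oc3c(OC)c(OC(=O)c4cc(OC)c(OC)cc4OC)c(OC)c(O)c3c(=O)c2OC)cc1OC
A3 | alternative 2 | 5,7-dihydroxy-3,6,8-trimethoxy-4H-chromen-4-one | COc1coc2c(OC)c(O)c(OC)c(O)c2c1=O
A4 | alternative 2 | 1,2,4-trimethoxybenzene | COc1ccc(OC)c(OC)c1
A5 | alternative 3 | 1-[4-(benzyloxy)-2,3,5,6-tetramethoxyphenyl]-3-(2,4,5-trimethoxyphenyl)prop-2-yn-1-one | COc1cc(OC)c(C#CC(=O)c2c(OC)c(OC)c(OCc3ccccc3)c(OC)c2OC)cc1OC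
A6 | alternative 3 | 7-(benzyloxy)-3-iodo-5,6,8-trimethoxy-2-(2,4,5-trimethoxyphenyl)-4H-chromen-4-one | COc1cc(OC)c(-c2oc3c(OC)c(OCc4ccccc4)c(OC)c(OC)c3c(=O)c2I)cc1OC
A7 | alternative 3 | 7-(benzyloxy)-3,5,6,8-tetramethoxy-2-(2,4,5-trimethoxyphenyl)-4H-chromen-4-one | COc1cc(OC)c(-c2oc3c(OC)c(OCc4ccccc4)c(OC)c(OC)c3c(=O)c2OC)cc1OC
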